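## Retrosynthetic overview

1. C3 carbinol from CBS reduction of the macrocyclic enone, which comes from a Nozaki–Hiyama–Kishi closure of the C3–C4 bond (14-membered ring formed last).
2. α-Methylene ε-lactone from decarboxylative methylenation of an α-carboxy lactone, itself formed by 7-exo opening of an (11S,12S)-epoxide by a malonic acid with inversion at C12 (lactone is the second ring).
3. C8–C9 bond from B-alkyl Suzuki coupling of a vinyl-epoxide-derived borane with C2-symmetric (2E,5E)-2,6-diiodohepta-2,5-diene, which supplies both trisubstituted E-alkenes.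
4. C1 stereocentre from an organocatalytic malonate Michael addition to an enal made by cross-metathesis of the prenyl terminus.
5. C11/C12 from Sharpless epoxidation of geraniol (oxirane is the first ring).

Assumptions: cembrane numbering is used in the explanations (C1 = ring CH bearing acrylate carbon C15; C3 = CHOH; C11 = CHOAc; C12 = lactone C–O). Catalysts and ligands are treated as commercial. The C15 epimer mixture in compound 15 is inconsequential because C15 becomes sp2. This route has not been run; conditions are precedent-based.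

## Route

**Step 1**
Reactants: 1, 1-bromo-2-butyne; 2, 1-propynylmagnesium bromide
Product: 3, hepta-2,5-diyne
Conditions: CuCl (5 mol %), THF, 0 °C → rt
Reagents that add atoms: none
Why: Cu(I)-catalysed SN2 propargylation of an alkynyl Grignard is the standard entry to skipped diynes.

**Step 2**
Reactants: 3, hepta-2,5-diyne
Product: 4, (2E,5E)-2,6-diiodohepta-2,5-diene
Conditions: Cp2Zr(H)Cl (2.6 equiv), THF, rt → 40 °C; then I2, 0 °C
Reagents that add atoms: iodine, II
Why: Double hydrozirconation adds H–Zr syn with Zr equilibrating to the less hindered methyl-bearing carbon, and iodinolysis with retention gives both (E)-2-iodoalkene termini.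

**Step 3**
Reactants: 5, geraniol
Product: 6, (2S,3S)-2,3-epoxygeraniol
Conditions: Ti(OiPr)4 (5 mol %), L-(+)-DET (7.5 mol %), t-BuOOH, 4 Å MS, CH2Cl2, −20 °C
Reagents that add atoms: tert-butyl hydroperoxide, CC(C)(C)OO
Why: Sharpless asymmetric epoxidation touches only the allylic-alcohol alkene, and L-(+)-tartrate gives the (2S,3S)-epoxide, fixing C11 (S) and the face from which C12 will later be inverted.

**Step 4**
Reactants: 6, (2S,3S)-2,3-epoxygeraniol; 7, (E)-crotonaldehyde (excess)
Product: 8, (E)-5-[(2S,3S)-3-(hydroxymethyl)-2-methyloxiran-2-yl]pent-2-enal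
Conditions: Hoveyda–Grubbs II (5 mol %), CH2Cl2, 40 °C
Reagents that add atoms: none
Why: Olefin cross-metathesis of the isopropylidene terminus, the only alkene in 6, with an enal partner gives the E-enal (C1=C2–C3HO).

**Step 5**
Reactants: 8, epoxy enal; 9, dimethyl malonate
Product: 10, dimethyl 2-{(3R)-1-[(2S,3S)-3-(hydroxymethyl)-2-methyloxiran-2-yl]-5-oxopentan-3-yl}malonate
Conditions: (S)-α,α-bis[3,5-bis(trifluoromethyl)phenyl]prolinol TMS ether (10 mol %), EtOH, 0 °C → rt
Reagents that add atoms: none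
Why: Iminium-catalysed (Jørgensen–Hayashi) Michael addition; the (S)-catalyst shields one face of the E-iminium so malonate adds to the other, giving C1 (R) and delivering C15/C16 and the free C3 aldehyde.

**Step 6**
Reactants: 10, Michael adduct
Product: 11, dimethyl 2-{(3R)-1-[(2S,3S)-3-(hydroxymethyl)-2-methyloxiran-2-yl]-5,5-dimethoxypentan-3-yl}malonate
Conditions: HC(OMe)3, PPTS (5 mol %), MeOH, 0 °C; Et3N quench
Reagents that add atoms: trimethyl orthoformate, COC(OC)OC (methanol, CO)
Why: Acetalisation of the aldehyde is much faster than acid methanolysis of the trisubstituted epoxide and masks C3 for the following steps.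

**Step 7**
Reactants: 11, epoxy alcohol
Product: 12, dimethyl 2-{(3R)-1-[(2S,3R)-3-formyl-2-methyloxiran-2-yl]-5,5-dimethoxypentan-3-yl}malonate
Conditions: SO3·pyridine, DMSO, i-Pr2NEt, CH2Cl2, 0 °C
Reagents that add atoms: none
Why: Parikh–Doering oxidation is non-acidic and gives the α,β-epoxy aldehyde without touching epoxide, acetal or malonate (descriptor change at the oxirane CH is only a CIP priority change).

**Step 8**
Reactants: 12, epoxy aldehyde
Product: 13, dimethyl 2-{(3R)-5,5-dimethoxy-1-[(2S,3S)-2-methyl-3-vinyloxiran-2-yl]pentan-3-yl}malonate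
Conditions: Ph3PCH3Br, KHMDS (2.5 equiv ylide), THF, −78 → 0 °C
Reagents that add atoms: methyltriphenylphosphonium bromide, C[P+](c1ccccc1)(c1ccccc1)c1ccccc1.[Br-]
Why: Wittig methylenation adds C9; the extra ylide compensates for reversible deprotonation of the malonate C–H, and no stereocentre is affected.

**Step 9**
Reactants: 13, vinyl epoxide; 4, (2E,5E)-2,6-diiodohepta-2,5-diene (3 equiv, excess recovered)
Product: 14, dimethyl 2-{(3R)-1-[(2S,3S)-3-[(3E,6E)-7-iodo-3-methylocta-3,6-dien-1-yl]-2-methyloxiran-2-yl]-5,5-dimethoxypentan-3-yl}malonate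
Conditions: 9-BBN, THF, 0 °C → rt; then 4, PdCl2(dppf) (5 mol %), AsPh3, aq Cs2CO3, DMF, rt
Reagents that add atoms: none
Why: 9-BBN hydroborates the only alkene at its terminus, and B-alkyl Suzuki–Miyaura coupling with excess symmetric diiodide gives mono-coupling with retention of E geometry, forming C8–C9 and leaving the C4 vinyl iodide.

**Step 10**
Reactants: 14, epoxy malonate
Product: 15, (4R,7R)-4-(2,2-dimethoxyethyl)-7-[(1S,4E,7E)-1-hydroxy-8-iodo-4-methylnona-4,7-dien-1-yl]-7-methyl-2-oxooxepane-3-carboxylic acid (C3 epimers)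
Conditions: LiOH, THF/MeOH/H2O, 40 °C; cold pH 3 work-up; then CSA (5 mol %), CH2Cl2 (0.01 M), 0 °C → rt
Reagents that add atoms: lithium hydroxide, [Li+].[OH-]; water, O
Why: Saponification gives the malonic acid, which opens the protonated epoxide in a 7-exo-tet mode at the tertiary carbon with inversion, so C12 becomes R while C11 keeps its S oxygen as the free alcohol.

**Step 11**
Reactants: 15, α-carboxy lactone
Product: 16, (4R,7R)-4-(2,2-dimethoxyethyl)-7-[(1S,4E,7E)-1-hydroxy-8-iodo-4-methylnona-4,7-dien-1-yl]-7-methyl-3-methylideneoxepan-2-one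
Conditions: (CH2O)n, Et2NH, EtOAc, 70 °C
Reagents that add atoms: formaldehyde, C=O
Why: Decarboxylative Mannich methylenation of a malonic half-ester acid installs the exocyclic methylene (C17) and removes the C15 stereocentre.

**Step 12**
Reactants: 16, hydroxy lactone
Product: 17, (1S,4E,7E)-1-[(2R,5R)-5-(2,2-dimethoxyethyl)-2-methyl-6-methylidene-7-oxooxepan-2-yl]-8-iodo-4-methylnona-4,7-dien-1-yl acetate
Conditions: Ac2O, pyridine, DMAP, CH2Cl2, rt
Reagents that add atoms: acetic anhydride, CC(=O)OC(C)=O
Why: DMAP-catalysed acylation of the only free hydroxyl (C11) proceeds with retention.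

**Step 13**
Reactants: 17, acetal
Product: 18, (1S,4E,7E)-8-iodo-4-methyl-1-[(2R,5R)-2-methyl-6-methylidene-7-oxo-5-(2-oxoethyl)oxepan-2-yl]nona-4,7-dien-1-yl acetate
Conditions: PPTS, acetone/H2O (10:1), 45 °C
Reagents that add atoms: water, O
Why: Mild acetal hydrolysis releases the C3 aldehyde; acetate, α-methylene lactone and vinyl iodide are stable to it.

**Step 14**
Reactants: 18, iodo aldehyde
Product: 19, (1R,11S,12R,4E,7E)-11-acetoxy-3-hydroxycembra-4,7,15(17)-trien-16,12-olide as a mixture of C3 epimers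
Conditions: CrCl2 (8 equiv), NiCl2 (2 mol %), DMSO/THF, rt, 3 mM, slow addition
Reagents that add atoms: none
Why: Nozaki–Hiyama–Kishi macrocyclisation is aldehyde-selective and retains the vinyl iodide geometry (4E); C3 is formed under substrate control and is corrected in the next two steps.

**Step 15**
Reactants: 19, macrocyclic allylic alcohols
Product: 20, (1R,11S,12R,4E,7E)-11-acetoxy-3-oxocembra-4,7,15(17)-trien-16,12-olide
Conditions: Dess–Martin periodinane, NaHCO3, CH2Cl2, 0 °C
Reagents that add atoms: none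
Why: Buffered Dess–Martin oxidation converges both C3 epimers to one enone without isomerising the skipped diene.

**Step 16**
Reactants: 20, macrocyclic enone
Product: 21, target
Conditions: (S)-Me-CBS (1.2 equiv), catecholborane, toluene, −78 °C
Reagents that add atoms: none
Why: Corey–Bakshi–Shibata reduction with the α-methylalkenyl group as the large substituent gives the (3R)-allylic alcohol by 1,2-reduction, leaving the enoate and acetate untouched at −78 °C.

## Compound list

1 | 1-bromo-2-butyne | CC#CCBr | starting material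
2 | 1-propynylmagnesium bromide | CC#C[Mg]Br | starting material
3 | hepta-2,5-diyne | CC#CCC#CC | intermediate
4 | (2E,5E)-2,6-diiodohepta-2,5-diene | I/C(C)=C/C/C=C(\C)I | intermediate
5 | geraniol | CC(C)=CCC/C(C)=C/CO | starting material
6 | (2S,3S)-2,3-epoxygeraniol | OC[C@@H]1O[C@@]1(C)CCC=C(C)C | intermediate
7 | (E)-crotonaldehyde | C/C=C/C=O | starting material
8 | (E)-5-[(2S,3S)-3-(hydroxymethyl)-2-methyloxiran-2-yl]pent-2-enal | OC[C@@H]1O[C@@]1(C)CC/C=C/C=O | intermediate
9 | dimethyl malonate | COC(=O)CC(=O)OC | starting material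
10 | dimethyl 2-{(3R)-1-[(2S,3S)-3-(hydroxymethyl)-2-methyloxiran-2-yl]-5-oxopentan-3-yl}malonate | OC[C@@H]1O[C@@]1(C)CC[C@H](CC=O)C(C(=O)OC)C(=O)OC | intermediate
11 | dimethyl 2-{(3R)-1-[(2S,3S)-3-(hydroxymethyl)-2-methyloxiran-2-yl]-5,5-dimethoxypentan-3-yl}malonate | OC[C@@H]1O[C@@]1(C)CC[C@H](CC(OC)OC)C(C(=O)OC)C(=O)OC | intermediate
12 | dimethyl 2-{(3R)-1-[(2S,3R)-3-formyl-2-methyloxiran-2-yl]-5,5-dimethoxypentan-3-yl}malonate | O=C[C@@H]1O[C@@]1(C)CC[C@H](CC(OC)OC)C(C(=O)OC)C(=O)OC | intermediate
13 | dimethyl 2-{(3R)-5,5-dimethoxy-1-[(2S,3S)-2-methyl-3-vinyloxiran-2-yl]pentan-3-yl}malonate | C=C[C@@H]1O[C@@]1(C)CC[C@H](CC(OC)OC)C(C(=O)OC)C(=O)OC | intermediate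
14 | dimethyl 2-{(3R)-1-[(2S,3S)-3-[(3E,6E)-7-iodo-3-methylocta-3,6-dien-1-yl]-2-methyloxiran-2-yl]-5,5-dimethoxypentan-3-yl}malonate | I/C(C)=C/C/C=C(\C)CC[C@@H]1O[C@@]1(C)CC[C@H](CC(OC)OC)C(C(=O)OC)C(=O)OC | intermediate
15 | (4R,7R)-4-(2,2-dimethoxyethyl)-7-[(1S,4E,7E)-1-hydroxy-8-iodo-4-methylnona-4,7-dien-1-yl]-7-methyl-2-oxooxepane-3-carboxylic acid (C3 epimers) | I/C(C)=C/C/C=C(\C)CC[C@H](O)[C@@]1(C)CC[C@H](CC(OC)OC)C(C(=O)O)C(=O)O1 | intermediate
16 | (4R,7R)-4-(2,2-dimethoxyethyl)-7-[(1S,4E,7E)-1-hydroxy-8-iodo-4-methylnona-4,7-dien-1-yl]-7-methyl-3-methylideneoxepan-2-one | I/C(C)=C/C/C=C(\C)CC[C@H](O)[C@@]1(C)CC[C@H](CC(OC)OC)C(=C)C(=O)O1 | intermediate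
17 | (1S,4E,7E)-1-[(2R,5R)-5-(2,2-dimethoxyethyl)-2-methyl-6-methylidene-7-oxooxepan-2-yl]-8-iodo-4-methylnona-4,7-dien-1-yl acetate | I/C(C)=C/C/C=C(\C)CC[C@H](OC(C)=O)[C@@]1(C)CC[C@H](CC(OC)OC)C(=C)C(=O)O1 | intermediate
18 | (1S,4E,7E)-8-iodo-4-methyl-1-[(2R,5R)-2-methyl-6-methylidene-7-oxo-5-(2-oxoethyl)oxepan-2-yl]nona-4,7-dien-1-yl acetate | I/C(C)=C/C/C=C(\C)CC[C@H](OC(C)=O)[C@@]1(C)CC[C@H](CC=O)C(=C)C(=O)O1 | intermediate
19 | (1R,11S,12R,4E,7E)-11-acetoxy-3-hydroxycembra-4,7,15(17)-trien-16,12-olide (C3 epimers) | C=C1C(=O)O[C@]2(C)CC[C@@H]1CC(O)/C(C)=C/C/C=C(\C)CC[C@@H]2OC(C)=O | intermediate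
20 | (1R,11S,12R,4E,7E)-11-acetoxy-3-oxocembra-4,7,15(17)-trien-16,12-olide | C=C1C(=O)O[C@]2(C)CC[C@@H]1CC(=O)/C(C)=C/C/C=C(\C)CC[C@@H]2OC(C)=O | intermediate
21 | target, (1R,3R,11S,12R,4E,7E) | C=C1C(=O)O[C@]2(C)CC[C@@H]1C[C@@H](O)/C(C)=C/C/C=C(\C)CC[C@@H]2OC(C)=O | target

## Summary

Total steps: 16. Longest linear sequence: 14 (geraniol → target, steps 3–16); the 2-step diiodide branch joins at step 9.

Steps most likely to fail, with fallbacks:

1. **Step 10 (epoxide-opening lactonisation).** Risks are epoxide hydrolysis, loss of stereospecificity at the tertiary carbon, or participation of the C7=C8 alkene. Fallback: switch from C–O alkylation to O-acylation. Hydrolyse epoxide 6 at the start (acid, C3 attack with inversion) to fix the anti C11/C12 diol, carry it as C11–OAc / C12–OH, and close the ε-lactone late by Shiina or Yamaguchi acylation of the tertiary alcohol with the 2-substituted acrylic acid.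

2. **Step 14 (NHK macrocyclisation).** Risks are oligomerisation or interference from the α-methylene lactone. Fallback: reverse the roles of the two couplings. Do an intermolecular NHK of the C3 aldehyde with excess diiodide 4 early (then oxidation/CBS and O-silylation), and close the 14-membered ring at C8–C9 by intramolecular B-alkyl Suzuki coupling.

3. **Step 16 (CBS reduction of the macrocyclic skipped dienone).** Risks are low selectivity in the macrocycle, conjugate reduction, or isomerisation into conjugation. Fallback: set C3 in the C–C bond-forming event with a catalytic asymmetric NHK using a Kishi chiral sulfonamide–Cr catalyst, which removes the enone stage altogether.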